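**Plan**

The target is a tridepside with no stereocentre. Ring A is the 2-hydroxy-4-methoxy-6-methylbenzoyl end, ring B the central unit and ring C the methyl ester end; each ring is numbered from its carboxyl-bearing carbon as C1.
Retrosynthesis cuts the A–B ester C–O bond first (acid 9 + diphenol 17), then the B–C ester C–O bond (acid 14 + phenol 13); rings B and C both come from methyl orsellinate.
Ring A is cut at C6–CH3 and C1–CO2H. The C6 methyl and C1 carboxyl are adjacent, C1 has the C2 oxygen on its other side, and the C4 oxygen is meta to it, so 3,5-dimethoxybenzyne can accept CH3 at C6 and CO2 at C1.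
Forward: the aryne coupling gives acid 7 and BCl3 frees its C2–OH (9); methyl orsellinate gives phenol 13 and acid 14, which are joined and debenzylated to 17; 9 then acylates the ring B C4–OH.
There is no stereochemistry to set; all selectivity is regiochemical and rests on chelation of ortho oxygen groups to carbonyl groups.

Key step: step 1

Remark: lithium and potassium salts that are only protonated on work-up are treated as the neutral acids or phenols obtained after acidification and are not numbered separately.

**Route**

Step 1
Reactants: 1 1-fluoro-3,5-dimethoxybenzene; 2 methyllithium; 3 carbon dioxide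
Product: 7 2,4-dimethoxy-6-methylbenzoic acid, via 2-fluoro-4,6-dimethoxyphenyllithium 4 (not isolated), via 3,5-dimethoxybenzyne 5 (not isolated), via 2,4-dimethoxy-6-methylphenyllithium 6 (not isolated)
Conditions: n-BuLi (1.0 equiv), THF, −78 °C; MeLi (2.5 equiv, Et2O), −78 to −10 °C; CO2 (excess), −78 °C; aq HCl
Reagents that add atoms: none
Why: n-BuLi should remove the ring proton of 1 that lies between fluorine and a methoxy group, and on warming the aryllithium 4 should expel LiF to give aryne 5, the only aryne the symmetric fluoroarene can form. MeLi is expected to add to the aryne carbon remote from the neighbouring methoxy group, since this puts the carbanion on the carbon next to oxygen, where it is stabilised inductively and by lithium coordination; CO2 then traps aryllithium 6 at that carbon. The closest known reaction type is the three-component coupling of 3-methoxybenzynes, generated from 3-fluoroanisoles, with organolithium or Grignard reagents and an electrophile, which gives 6-alkyl-2-methoxybenzoic acids. No ring is formed and no stereocentre is created. The selectivity needed is regiochemical, in the metalation (beside fluorine, not between the two methoxy groups) and in the methyl addition; the first is secured by the acidifying fluorine, the second by the methoxy group flanking the triple bond. Using exactly one equivalent of n-BuLi before MeLi is added should keep butyl out of the product.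

Step 2
Reactants: 7 2,4-dimethoxy-6-methylbenzoic acid
Product: 9 2-hydroxy-4-methoxy-6-methylbenzoic acid (everninic acid), via cyclic chloroboronate 8 (not isolated)
Conditions: BCl3 (2.2 equiv), CH2Cl2, −78 to 0 °C; cold H2O
Reagents that add atoms: none
Why: In this chelation-directed Lewis acid ether cleavage BCl3 binds the carboxyl group and the adjacent C2 methoxy oxygen in a six-membered chelate, so chloride should remove only that methyl group and leave the unchelated C4 methyl ether.

Step 3
Reactants: 10 methyl orsellinate (methyl 2,4-dihydroxy-6-methylbenzoate)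
Product: 11 methyl 4-(benzyloxy)-2-hydroxy-6-methylbenzoate
Conditions: BnBr (1.05 equiv), K2CO3, acetone, reflux
Reagents that add atoms: benzyl bromide, BrCc1ccccc1
Why: This Williamson ether synthesis with a weak base should alkylate only the C4–OH, because the C2–OH is hydrogen-bonded to the ester carbonyl and far less nucleophilic.

Step 4
Reactants: 11 methyl 4-(benzyloxy)-2-hydroxy-6-methylbenzoate
Product: 12 methyl 4-(benzyloxy)-2-methoxy-6-methylbenzoate
Conditions: MeI (3 equiv), K2CO3, DMF, 50 °C
Reagents that add atoms: iodomethane, CI
Why: Williamson O-methylation in a polar aprotic solvent with excess MeI should force alkylation of the chelated phenol, the only nucleophilic site left.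

Step 5
Reactants: 12 methyl 4-(benzyloxy)-2-methoxy-6-methylbenzoate
Product: 13 methyl 4-hydroxy-2-methoxy-6-methylbenzoate
Conditions: H2 (1 atm), 10% Pd/C, EtOAc, rt
Reagents that add atoms: none
Why: Catalytic hydrogenolysis of the benzyl ether should free the C4 phenol of ring C without affecting the methyl ester or the methyl ether.

Step 6
Reactants: 11 methyl 4-(benzyloxy)-2-hydroxy-6-methylbenzoate
Product: 14 4-(benzyloxy)-2-hydroxy-6-methylbenzoic acid
Conditions: KOH, DMSO/H2O, 80 °C; cold aq HCl to pH 2
Reagents that add atoms: potassium hydroxide, [K+].[OH-]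
Why: Saponification with KOH in aqueous DMSO is the established way to hydrolyse di-ortho-substituted benzoates, the benzyl ether is stable to base, and cold acidification should avoid decarboxylation of the electron-rich acid.

Step 7
Reactants: 14 4-(benzyloxy)-2-hydroxy-6-methylbenzoic acid; 13 methyl 4-hydroxy-2-methoxy-6-methylbenzoate
Product: 16 methyl 4-{[4-(benzyloxy)-2-hydroxy-6-methylbenzoyl]oxy}-2-methoxy-6-methylbenzoate, via mixed trifluoroacetic anhydride 15 (not isolated)
Conditions: (CF3CO)2O, toluene, 0 °C to rt
Reagents that add atoms: none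
Why: In this mixed-anhydride depside esterification the aroyl trifluoroacetate should acylate the only unchelated phenol, the C4–OH of 13, while the C2–OH of the acid stays hydrogen-bonded to its own carbonyl and unreactive.

Step 8
Reactants: 16 methyl 4-{[4-(benzyloxy)-2-hydroxy-6-methylbenzoyl]oxy}-2-methoxy-6-methylbenzoate
Product: 17 methyl 4-[(2,4-dihydroxy-6-methylbenzoyl)oxy]-2-methoxy-6-methylbenzoate
Conditions: H2 (1 atm), 10% Pd/C, EtOAc, rt
Reagents that add atoms: none
Why: Catalytic hydrogenolysis in a non-nucleophilic solvent should remove the benzyl ether and leave the aryl ester and methyl ester intact.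

Step 9
Reactants: 9 2-hydroxy-4-methoxy-6-methylbenzoic acid; 17 methyl 4-[(2,4-dihydroxy-6-methylbenzoyl)oxy]-2-methoxy-6-methylbenzoate
Product: 19 methyl 4-({2-hydroxy-4-[(2-hydroxy-4-methoxy-6-methylbenzoyl)oxy]-6-methylbenzoyl}oxy)-2-methoxy-6-methylbenzoate, via mixed trifluoroacetic anhydride 18 (not isolated)
Conditions: (CF3CO)2O, toluene, 0 °C to rt
Reagents that add atoms: none
Why: The same mixed-anhydride depside esterification should deliver the ring A acyl group to the free C4–OH of ring B, since the C2–OH groups of 17 and of the activated acid are both chelated to ester carbonyls and react much more slowly.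

**Compound list**

1 | 1-fluoro-3,5-dimethoxybenzene | COc1cc(F)cc(OC)c1 | starting material
2 | methyllithium | [Li]C | starting material
3 | carbon dioxide | O=C=O | starting material
4 | 2-fluoro-4,6-dimethoxyphenyllithium | [Li]c1c(F)cc(OC)cc1OC | intermediate
5 | 3,5-dimethoxybenzyne (1,2-didehydro-3,5-dimethoxybenzene) | COC1=CC(OC)=CC#C1 | intermediate
6 | 2,4-dimethoxy-6-methylphenyllithium | [Li]c1c(C)cc(OC)cc1OC | intermediate
7 | 2,4-dimethoxy-6-methylbenzoic acid | COc1cc(C)c(C(=O)O)c(OC)c1 | intermediate
8 | 2-chloro-7-methoxy-5-methyl-4H-1,3,2-benzodioxaborin-4-one (cyclic chloroboronate) | COc1cc(C)c2C(=O)OB(Cl)Oc2c1 | intermediate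
9 | 2-hydroxy-4-methoxy-6-methylbenzoic acid (everninic acid) | COc1cc(C)c(C(=O)O)c(O)c1 | intermediate
10 | methyl 2,4-dihydroxy-6-methylbenzoate (methyl orsellinate) | COC(=O)c1c(C)cc(O)cc1O | starting material
11 | methyl 4-(benzyloxy)-2-hydroxy-6-methylbenzoate | COC(=O)c1c(C)cc(OCc2ccccc2)cc1O | intermediate
12 | methyl 4-(benzyloxy)-2-methoxy-6-methylbenzoate | COC(=O)c1c(C)cc(OCc2ccccc2)cc1OC | intermediate
13 | methyl 4-hydroxy-2-methoxy-6-methylbenzoate | COC(=O)c1c(C)cc(O)cc1OC | intermediate
14 | 4-(benzyloxy)-2-hydroxy-6-methylbenzoic acid | OC(=O)c1c(C)cc(OCc2ccccc2)cc1O | intermediate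
15 | 4-(benzyloxy)-2-hydroxy-6-methylbenzoic trifluoroacetic anhydride | O=C(OC(=O)C(F)(F)F)c1c(C)cc(OCc2ccccc2)cc1O | intermediate
16 | methyl 4-{[4-(benzyloxy)-2-hydroxy-6-methylbenzoyl]oxy}-2-methoxy-6-methylbenzoate | COC(=O)c1c(C)cc(OC(=O)c2c(C)cc(OCc3ccccc3)cc2O)cc1OC | intermediate
17 | methyl 4-[(2,4-dihydroxy-6-methylbenzoyl)oxy]-2-methoxy-6-methylbenzoate | COC(=O)c1c(C)cc(OC(=O)c2c(C)cc(O)cc2O)cc1OC | intermediate
18 | 2-hydroxy-4-methoxy-6-methylbenzoic trifluoroacetic anhydride | COc1cc(C)c(C(=O)OC(=O)C(F)(F)F)c(O)c1 | intermediate
19 | methyl 4-({2-hydroxy-4-[(2-hydroxy-4-methoxy-6-methylbenzoyl)oxy]-6-methylbenzoyl}oxy)-2-methoxy-6-methylbenzoate | COC(=O)c1c(C)cc(OC(=O)c2c(C)cc(OC(=O)c3c(C)cc(OC)cc3O)cc2O)cc1OC | target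

**Count and risks**

Total step count: 9. Longest linear sequence: 6 steps (steps 3, 4, 5, 7, 8, 9, from methyl orsellinate 10 to 19); the ring A arm contributes steps 1, 2 and 9.

The three steps most likely to fail:

Step 1. Metalation may occur partly between the two methoxy groups, where the aryllithium cannot eliminate and is simply carboxylated. Butyl may add to the aryne in place of methyl, or the aryne may be consumed by its own aryllithium precursor. The fallback abandons the aryne and sets out from methyl orsellinate 10: exhaustive O-methylation (excess MeI, K2CO3, DMF, 60 °C) should give methyl 2,4-dimethoxy-6-methylbenzoate F1, and saponification (KOH, DMSO/H2O, 90 °C, then cold HCl) returns to the route at 7.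

Step 2. The Lewis acid may also cleave the C4 methyl ether, or the electron-rich acid may lose CO2 during the reaction or the acidic work-up. The fallback avoids any demethylation and sets out from methyl orsellinate 10: selective alkylation of the unchelated C4–OH (MeI 1.05 equiv, K2CO3, acetone, reflux) should give methyl 2-hydroxy-4-methoxy-6-methylbenzoate F2, and saponification (KOH, DMSO/H2O, 80 °C, then cold HCl) returns to the route at 9.

Step 9. Acylation may also take place at the chelated hydroxyl of ring B, the activated hydroxy acid may condense with itself, or the acidic medium may promote acyl migration between the two depside esters. The fallback masks the ortho hydroxyl of the acid and uses a neutral coupling; it sets out from 9. Double benzylation (BnBr, K2CO3, DMF, 60 °C) should give benzyl 2-(benzyloxy)-4-methoxy-6-methylbenzoate F3, and saponification (KOH, DMSO/H2O, 80 °C) should give 2-(benzyloxy)-4-methoxy-6-methylbenzoic acid F4. Carbodiimide esterification of F4 with diphenol 17 (DCC, DMAP, CH2Cl2, rt) is expected to give methyl 4-({4-[(2-(benzyloxy)-4-methoxy-6-methylbenzoyl)oxy]-2-hydroxy-6-methylbenzoyl}oxy)-2-methoxy-6-methylbenzoate F5, and hydrogenolysis (H2, Pd/C, EtOAc) comes back to the route at 19.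

**Further compounds**

F1 | step 1 | methyl 2,4-dimethoxy-6-methylbenzoate | COC(=O)c1c(C)cc(OC)cc1OC
F2 | step 2 | methyl 2-hydroxy-4-methoxy-6-methylbenzoate | COC(=O)c1c(C)cc(OC)cc1O
F3 | step 9 | benzyl 2-(benzyloxy)-4-methoxy-6-methylbenzoate | COc1cc(C)c(C(=O)OCc2ccccc2)c(OCc3ccccc3)c1
F4 | step 9 | 2-(benzyloxy)-4-methoxy-6-methylbenzoic acid | COc1cc(C)c(C(=O)O)c(OCc2ccccc2)c1
F5 | step 9 | methyl 4-({4-[(2-(benzyloxy)-4-methoxy-6-methylbenzoyl)oxy]-2-hydroxy-6-methylbenzoyl}oxy)-2-methoxy-6-methylbenzoate | COC(=O)c1c(C)cc(OC(=O)c2c(C)cc(OC(=O)c3c(C)cc(OC)cc3OCc4ccccc4)cc2O)cc1OC
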